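The angelate on the side-chain carbinol and the acetate on C3 are removed first, leaving a 2,3-dihydrobenzofuran that carries two different silyl ethers.
The plan rests on C3 of the dihydrofuran ring: its oxygen sits next to C2, which carries O1 and the C(=CH2)CO2Me group, so O–C3–C2–C(=CH2) is a homoallylic alcohol. The C2–C3 bond is therefore cut to an ortho aryl aldehyde (C3) and a 2-(methoxycarbonyl)allylchromium whose γ carbon (C2) already bears O1.
Both partners sit in one allylic bromide, which is opened at the O1–C2 enol ether bond into a salicylaldehyde and a β-bromoacrylate made from methyl 2-(hydroxymethyl)acrylate. No hydride is used once the aldehyde is present, so it is carried unprotected.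
The salicylaldehyde comes from 4'-hydroxyacetophenone by asymmetric ketone reduction (side-chain stereocenter) and ortho-formylation.
Ring order: the benzene ring is bought; the dihydrofuran ring O1–C2–C3–C3a–C7a is the only ring made, closed in the chromium step, which also sets C2 and C3.

Key step: step 9

Assumption 1: the sense of induction of the chiral ligand in this ring closure cannot be derived from intermolecular cases; a trial run settles the choice of enantiomer.
Assumption 2: the bromoalkene and enol ether geometries are drawn with bromine or aryloxy trans to the ester (the expected major isomers); mixtures are acceptable, because the addition–elimination and the allylchromium both equilibrate this alkene.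

Step 1
Reactants: 1 4'-hydroxyacetophenone
Product: 2 4'-(tert-butyldimethylsilyloxy)acetophenone
Conditions: TBSCl, imidazole, DMF, rt
Reagents that add atoms: tert-butyldimethylsilyl chloride, CC(C)(C)[Si](C)(C)Cl
Why: Silylation of the phenol with a silyl chloride and imidazole removes the acidic proton that would consume borane and erode selectivity in the next step.

Step 2
Reactants: 2 4'-(tert-butyldimethylsilyloxy)acetophenone
Product: 3 (1S)-1-[4-(tert-butyldimethylsilyloxy)phenyl]ethanol
Conditions: (R)-1-methyl-3,3-diphenyltetrahydro-1H,3H-pyrrolo[1,2-c][1,3,2]oxazaborole (10 mol%), BH3·SMe2, THF, 0 °C; MeOH quench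
Reagents that add atoms: none
Why: Corey–Bakshi–Shibata reduction, in which the (R)-oxazaborolidine binds borane and the ketone so that hydride reaches the carbonyl face giving the (S)-carbinol, with aryl as the large and methyl as the small substituent.

Step 3
Reactants: 3 (1S)-1-[4-(tert-butyldimethylsilyloxy)phenyl]ethanol
Product: 5 4-[(1S)-1-(tert-butyldimethylsilyloxy)ethyl]phenol, via bis-silyl ether 4 (not isolated)
Conditions: TBSCl, imidazole, DMF, rt; then H2O, Cs2CO3 (0.5 equiv), rt
Reagents that add atoms: tert-butyldimethylsilyl chloride, CC(C)(C)[Si](C)(C)Cl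
Why: Silylation of the secondary alcohol is followed by carbonate-mediated hydrolysis that cleaves only the aryl silyl ether (phenoxide is the far better leaving group), and the stereocenter is not involved.

Step 4
Reactants: 5 4-[(1S)-1-(tert-butyldimethylsilyloxy)ethyl]phenol
Product: 6 5-[(1S)-1-(tert-butyldimethylsilyloxy)ethyl]-2-hydroxybenzaldehyde
Conditions: MgCl2, Et3N, (CH2O)n, THF, reflux
Reagents that add atoms: paraformaldehyde (as formaldehyde), C=O
Why: Magnesium-mediated ortho-formylation (Casnati–Skattebøl), in which the magnesium phenoxide directs formaldehyde to the ortho carbon and a second formaldehyde oxidises the hydroxymethyl intermediate by hydride transfer; the two ortho positions are equivalent and the silyl ether and stereocenter are untouched.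

Step 5
Reactants: 7 methyl 2-(hydroxymethyl)acrylate
Product: 8 methyl 2-[(triethylsilyloxy)methyl]acrylate
Conditions: TESCl, imidazole, CH2Cl2, 0 °C
Reagents that add atoms: chlorotriethylsilane, CC[Si](Cl)(CC)CC
Why: Standard silylation of a primary alcohol, which keeps the hydroxyl from closing an epoxide on the tertiary bromide formed in the next step.

Step 6
Reactants: 8 methyl 2-[(triethylsilyloxy)methyl]acrylate
Product: 10 methyl (E)-3-bromo-2-[(triethylsilyloxy)methyl]acrylate, via dibromide 9 (not isolated)
Conditions: Br2, CH2Cl2, 0 °C to rt; then DBU, 0 °C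
Reagents that add atoms: bromine, BrBr
Why: Bromination–dehydrobromination, in which bromine adds across the acrylate and DBU removes HBr by E2 from the more acidic CH2Br hydrogen and the tertiary α-bromide to give the β-bromoacrylate.

Step 7
Reactants: 6 5-[(1S)-1-(tert-butyldimethylsilyloxy)ethyl]-2-hydroxybenzaldehyde; 10 methyl (E)-3-bromo-2-[(triethylsilyloxy)methyl]acrylate
Product: 12 methyl (E)-3-{4-[(1S)-1-(tert-butyldimethylsilyloxy)ethyl]-2-formylphenoxy}-2-(hydroxymethyl)acrylate, via triethylsilyl ether 11 (not isolated)
Conditions: Cs2CO3, DMF, 50 °C; crude 11 in AcOH/THF/H2O, rt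
Reagents that add atoms: none
Why: Addition–elimination (nucleophilic vinylic substitution) of the phenoxide on the β-bromoacrylate expels bromide and gives the push–pull enol ether while the free aldehyde is inert to carbonate, and aqueous acetic acid then frees the primary alcohol from the labile triethylsilyl group and leaves the secondary tert-butyldimethylsilyl ether in place.

Step 8
Reactants: 12 methyl (E)-3-{4-[(1S)-1-(tert-butyldimethylsilyloxy)ethyl]-2-formylphenoxy}-2-(hydroxymethyl)acrylate
Product: 13 methyl (Z)-2-(bromomethyl)-3-{4-[(1S)-1-(tert-butyldimethylsilyloxy)ethyl]-2-formylphenoxy}acrylate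
Conditions: PPh3, NBS, CH2Cl2, −20 to 0 °C
Reagents that add atoms: N-bromosuccinimide, O=C1CCC(=O)N1Br
Why: Appel-type bromination, in which phosphonium activation of the primary allylic alcohol and displacement by bromide proceed below 0 °C without touching the aldehyde or the silyl ether, and an SN2' detour through the α-bromo ether would collapse to the same conjugated bromide.

Step 9
Reactants: 13 methyl (Z)-2-(bromomethyl)-3-{4-[(1S)-1-(tert-butyldimethylsilyloxy)ethyl]-2-formylphenoxy}acrylate
Product: 16 methyl 2-[(2S,3S)-5-[(1S)-1-(tert-butyldimethylsilyloxy)ethyl]-3-(trimethylsilyloxy)-2,3-dihydrobenzofuran-2-yl]acrylate, via allylchromium complex 14 (not isolated), via chromium alkoxide 15 (not isolated)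
Conditions: CrCl2 (10 mol%), chiral 3,6-diphenyl-1,8-bis(4-isopropyl-4,5-dihydrooxazol-2-yl)-9H-carbazole (12 mol%, the enantiomer that gives 16), i-Pr2NEt (30 mol%), Mn powder, Me3SiCl, THF, rt, slow addition of 13 at high dilution
Reagents that add atoms: chlorotrimethylsilane, C[Si](C)(C)Cl
Why: Proposed new method: divalent chromium, kept in turnover by Mn, should insert into the allylic C–Br bond of 13 to give the trivalent allylchromium 14 (its η1–η3 shifts make the alkene geometry of 13 irrelevant), which adds through the aryloxy-bearing γ carbon to the chromium-bound ortho aldehyde in a closed six-membered transition state, after which Me3SiCl silylates alkoxide 15 and releases the metal. The closest known reaction types are the catalytic enantioselective chromium 2-(alkoxycarbonyl)allylation of aldehydes, γ-selective additions of γ-alkoxyallylchromium reagents and stoichiometric ring-closing allylchromium additions; their merger in one catalytic asymmetric ring closure is the untested part. The dihydrofuran ring closes in the 5-exo-trig mode, C2 attacking the carbonyl carbon that becomes C3. The relative configuration is set by the tether: the nearly flat benzo-fused five-membered ring fits inside the six-membered array only with a small O–C3–C2–C(acrylate) torsion, so the C3 oxygen and the acrylate carbon must be cis. The absolute configuration is set by the chiral bis(oxazolinyl)carbazole on chromium, which selects the aldehyde face, and because the side-chain (S)-carbinol is fixed the wrong-face product is a diastereomer that can be removed at 18. The step needs γ over α attack, allylation over pinacol coupling and ring closure over oligomerisation; these rest on the closed transition state (α attack would need a seven-membered ring through an open one), on the fast reaction of the activated allylic bromide with divalent chromium, on the non-enolisable aldehyde held three atoms from the γ carbon and on slow addition at high dilution.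

Step 10
Reactants: 16 methyl 2-[(2S,3S)-5-[(1S)-1-(tert-butyldimethylsilyloxy)ethyl]-3-(trimethylsilyloxy)-2,3-dihydrobenzofuran-2-yl]acrylate
Product: 18 methyl 2-[(2S,3S)-3-acetoxy-5-[(1S)-1-(tert-butyldimethylsilyloxy)ethyl]-2,3-dihydrobenzofuran-2-yl]acrylate, via hydroxy ester 17 (not isolated)
Conditions: Ac2O, DMAP, pyridine, THF, −20 °C; HF·pyridine added slowly, to 0 °C
Reagents that add atoms: acetic anhydride, CC(=O)OC(C)=O
Why: Fluoride cleaves the trimethylsilyl ether far faster than the hindered tert-butyldimethylsilyl ether, and because the acylating agent is already present the C3 alcohol is acetylated by DMAP-catalysed acyl transfer as it is released, which is meant to outpace its lactonisation onto the cis methyl ester; neither stereocenter is touched.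

Step 11
Reactants: 18 methyl 2-[(2S,3S)-3-acetoxy-5-[(1S)-1-(tert-butyldimethylsilyloxy)ethyl]-2,3-dihydrobenzofuran-2-yl]acrylate
Product: 19 methyl 2-[(2S,3S)-3-acetoxy-5-[(1S)-1-hydroxyethyl]-2,3-dihydrobenzofuran-2-yl]acrylate
Conditions: HF·pyridine, pyridine, THF, 0 °C to rt
Reagents that add atoms: none
Why: Pyridine-buffered HF removes the secondary silyl ether by Si–F bond formation under conditions too weakly acidic to ionise either benzylic C–O bond and without a base that could attack the acetate or the acrylate.

Step 12
Reactants: 19 methyl 2-[(2S,3S)-3-acetoxy-5-[(1S)-1-hydroxyethyl]-2,3-dihydrobenzofuran-2-yl]acrylate; 20 angelic acid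
Product: 22 (1S)-1-{(2S,3S)-3-acetoxy-2-[1-(methoxycarbonyl)vinyl]-2,3-dihydrobenzofuran-5-yl}ethyl (2Z)-2-methylbut-2-enoate (CNP0168827.1), via mixed anhydride 21 (not isolated)
Conditions: 20, 2,4,6-Cl3C6H2COCl, Et3N, toluene, rt; then 19, DMAP, rt
Reagents that add atoms: none
Why: Yamaguchi esterification, in which the mixed anhydride of angelic acid acylates the secondary alcohol through an acylpyridinium under mild conditions that keep the (Z)-alkene from isomerising to the tiglate, and acylation at oxygen leaves the carbinol configuration unchanged.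

Compound list
1 | 4'-hydroxyacetophenone | CC(=O)c1ccc(O)cc1 | starting material
2 | 4'-(tert-butyldimethylsilyloxy)acetophenone | CC(=O)c1ccc(O[Si](C)(C)C(C)(C)C)cc1 | intermediate
3 | (1S)-1-[4-(tert-butyldimethylsilyloxy)phenyl]ethanol | C[C@H](O)c1ccc(O[Si](C)(C)C(C)(C)C)cc1 | intermediate
4 | tert-butyl{4-[(1S)-1-(tert-butyldimethylsilyloxy)ethyl]phenoxy}dimethylsilane (not isolated) | C[C@H](O[Si](C)(C)C(C)(C)C)c1ccc(O[Si](C)(C)C(C)(C)C)cc1 | intermediate
5 | 4-[(1S)-1-(tert-butyldimethylsilyloxy)ethyl]phenol | C[C@H](O[Si](C)(C)C(C)(C)C)c1ccc(O)cc1 | intermediate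
6 | 5-[(1S)-1-(tert-butyldimethylsilyloxy)ethyl]-2-hydroxybenzaldehyde | O=Cc1cc([C@H](C)O[Si](C)(C)C(C)(C)C)ccc1O | intermediate
7 | methyl 2-(hydroxymethyl)acrylate | C=C(CO)C(=O)OC | starting material
8 | methyl 2-[(triethylsilyloxy)methyl]acrylate | C=C(CO[Si](CC)(CC)CC)C(=O)OC | intermediate
9 | methyl 2,3-dibromo-2-[(triethylsilyloxy)methyl]propanoate, racemic (not isolated) | COC(=O)C(Br)(CBr)CO[Si](CC)(CC)CC | intermediate
10 | methyl (E)-3-bromo-2-[(triethylsilyloxy)methyl]acrylate | Br/C=C(\CO[Si](CC)(CC)CC)C(=O)OC | intermediate
11 | methyl (E)-3-{4-[(1S)-1-(tert-butyldimethylsilyloxy)ethyl]-2-formylphenoxy}-2-[(triethylsilyloxy)methyl]acrylate (not isolated) | O=Cc1cc([C@H](C)O[Si](C)(C)C(C)(C)C)ccc1O/C=C(\CO[Si](CC)(CC)CC)C(=O)OC | intermediate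
12 | methyl (E)-3-{4-[(1S)-1-(tert-butyldimethylsilyloxy)ethyl]-2-formylphenoxy}-2-(hydroxymethyl)acrylate | O=Cc1cc([C@H](C)O[Si](C)(C)C(C)(C)C)ccc1O/C=C(\CO)C(=O)OC | intermediate
13 | methyl (Z)-2-(bromomethyl)-3-{4-[(1S)-1-(tert-butyldimethylsilyloxy)ethyl]-2-formylphenoxy}acrylate | O=Cc1cc([C@H](C)O[Si](C)(C)C(C)(C)C)ccc1O/C=C(\CBr)C(=O)OC | intermediate
14 | trivalent allylchromium complex formed from 13, chiral ligand and chloride on chromium not drawn (not isolated) | O=Cc1cc([C@H](C)O[Si](C)(C)C(C)(C)C)ccc1O/C=C(\C[Cr])C(=O)OC | intermediate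
15 | chromium alkoxide of the ring-closed alcohol, ligands on chromium not drawn (not isolated) | C=C(C(=O)OC)[C@@H]1Oc2ccc([C@H](C)O[Si](C)(C)C(C)(C)C)cc2[C@@H]1O[Cr] | intermediate
16 | methyl 2-[(2S,3S)-5-[(1S)-1-(tert-butyldimethylsilyloxy)ethyl]-3-(trimethylsilyloxy)-2,3-dihydrobenzofuran-2-yl]acrylate | C=C(C(=O)OC)[C@@H]1Oc2ccc([C@H](C)O[Si](C)(C)C(C)(C)C)cc2[C@@H]1O[Si](C)(C)C | intermediate
17 | methyl 2-[(2S,3S)-5-[(1S)-1-(tert-butyldimethylsilyloxy)ethyl]-3-hydroxy-2,3-dihydrobenzofuran-2-yl]acrylate (not isolated) | C=C(C(=O)OC)[C@@H]1Oc2ccc([C@H](C)O[Si](C)(C)C(C)(C)C)cc2[C@@H]1O | intermediate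
18 | methyl 2-[(2S,3S)-3-acetoxy-5-[(1S)-1-(tert-butyldimethylsilyloxy)ethyl]-2,3-dihydrobenzofuran-2-yl]acrylate | C=C(C(=O)OC)[C@@H]1Oc2ccc([C@H](C)O[Si](C)(C)C(C)(C)C)cc2[C@@H]1OC(C)=O | intermediate
19 | methyl 2-[(2S,3S)-3-acetoxy-5-[(1S)-1-hydroxyethyl]-2,3-dihydrobenzofuran-2-yl]acrylate | C=C(C(=O)OC)[C@@H]1Oc2ccc([C@H](C)O)cc2[C@@H]1OC(C)=O | intermediate
20 | angelic acid, (2Z)-2-methylbut-2-enoic acid | C/C=C(/C)C(=O)O | starting material
21 | (2Z)-2-methylbut-2-enoic 2,4,6-trichlorobenzoic anhydride (not isolated) | C/C=C(/C)C(=O)OC(=O)c1c(Cl)cc(Cl)cc1Cl | intermediate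
22 | (1S)-1-{(2S,3S)-3-acetoxy-2-[1-(methoxycarbonyl)vinyl]-2,3-dihydrobenzofuran-5-yl}ethyl (2Z)-2-methylbut-2-enoate | C=C(C(=O)OC)[C@@H]1Oc2ccc([C@H](C)OC(=O)/C(C)=C\C)cc2[C@@H]1OC(C)=O | target

Total step count: 12 (steps 5 and 6 form the side branch to 10).
Longest linear sequence: 10 steps (1–4 and 7–12).

Steps most likely to fail

1. Step 9. The process at risk is poor discrimination between the two aldehyde faces in the tethered transition state, or loss of catalyst turnover. The fallback sets out from 13. A stoichiometric Barbier ring closure with indium metal in THF/H2O is a known reaction of 2-(bromomethyl)acrylates with aldehydes, also in the ring-closing mode. It should close the same ring through the same cyclic transition state without a chiral ligand and give 17 together with the diastereomer of opposite ring configuration, methyl 2-[(2R,3R)-5-[(1S)-1-(tert-butyldimethylsilyloxy)ethyl]-3-hydroxy-2,3-dihydrobenzofuran-2-yl]acrylate F1. Immediate acetylation of the crude mixture (Ac2O, pyridine, DMAP) would give 18 and methyl 2-[(2R,3R)-3-acetoxy-5-[(1S)-1-(tert-butyldimethylsilyloxy)ethyl]-2,3-dihydrobenzofuran-2-yl]acrylate F2. These two are diastereomers because of the fixed (S)-carbinol and are separated by preparative HPLC. The route is rejoined at 18.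

2. Step 10. The process at risk is lactonisation of the freed C3 hydroxyl onto the cis methyl ester before acetylation is complete, or premature loss of the second silyl ether. The fallback sets out from 16 and is an acylative exchange in which the alcohol is never released. Ac2O with catalytic Bi(OTf)3 in CH2Cl2 at low temperature is a known direct conversion of silyl ethers into acetates. It acylates the ether oxygen and expels the trimethylsilyl group as its acetate, and the small trimethylsilyl ether should react before the tert-butyldimethylsilyl ether. It comes back to the route at 18 and makes no new compound (F0).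

3. Step 6. The process at risk is dehydrobromination in the other direction (toward the silyloxymethyl carbon) or attack of DBU on the product, either of which would leave too little β-bromoacrylate for step 7. The fallback sets out from 6 and needs neither 8 nor 10. DABCO-catalysed conjugate addition of 6 to methyl propiolate in CH2Cl2 should give methyl (E)-3-{4-[(1S)-1-(tert-butyldimethylsilyloxy)ethyl]-2-formylphenoxy}acrylate F3. Bromine adds to the enol ether double bond to give methyl 2,3-dibromo-3-{4-[(1S)-1-(tert-butyldimethylsilyloxy)ethyl]-2-formylphenoxy}propanoate F4, which is not isolated. Et3N removes HBr from it to give methyl (Z)-2-bromo-3-{4-[(1S)-1-(tert-butyldimethylsilyloxy)ethyl]-2-formylphenoxy}acrylate F5. A Stille coupling of this bromide with Bu3SnCH2OH and Pd(PPh3)4 in dioxane installs the hydroxymethyl group and comes back to the route at 12.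

Further compounds
F1 | step 9 | methyl 2-[(2R,3R)-5-[(1S)-1-(tert-butyldimethylsilyloxy)ethyl]-3-hydroxy-2,3-dihydrobenzofuran-2-yl]acrylate | C=C(C(=O)OC)[C@H]1Oc2ccc([C@H](C)O[Si](C)(C)C(C)(C)C)cc2[C@H]1O
F2 | step 9 | methyl 2-[(2R,3R)-3-acetoxy-5-[(1S)-1-(tert-butyldimethylsilyloxy)ethyl]-2,3-dihydrobenzofuran-2-yl]acrylate | C=C(C(=O)OC)[C@H]1Oc2ccc([C@H](C)O[Si](C)(C)C(C)(C)C)cc2[C@H]1OC(C)=O
F0 | step 10 | none | none
F3 | step 6 | methyl (E)-3-{4-[(1S)-1-(tert-butyldimethylsilyloxy)ethyl]-2-formylphenoxy}acrylate | O=Cc1cc([C@H](C)O[Si](C)(C)C(C)(C)C)ccc1O/C=C/C(=O)OC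
F4 | step 6 | methyl 2,3-dibromo-3-{4-[(1S)-1-(tert-butyldimethylsilyloxy)ethyl]-2-formylphenoxy}propanoate (mixture at the two new centers) | O=Cc1cc([C@H](C)O[Si](C)(C)C(C)(C)C)ccc1OC(Br)C(Br)C(=O)OC
F5 | step 6 | methyl (Z)-2-bromo-3-{4-[(1S)-1-(tert-butyldimethylsilyloxy)ethyl]-2-formylphenoxy}acrylate | O=Cc1cc([C@H](C)O[Si](C)(C)C(C)(C)C)ccc1O/C=C(\Br)C(=O)OC
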